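## The problem

The target is a C40 pseudo-dimer. Two C20 oxylipin chains (locants C1–C20 for the half with the two free carbinols, C1′–C20′ for the other) are joined by the C10–C11′ bond and the C11–O–C12′ ether, which together form a fully substituted, all-trans oxolane (ring atoms O, C11, C10, C11′, C12′). Each ring carbon carries a different arm: C11 the C12 carbinol and a skipped (Z,Z)-diene, C10 the C9 carbinol on a trans-cyclopropyl δ-lactone, C11′ an E-alkene leading to a second, identical cyclopropyl lactone, and C12′ a second skipped diene. There are twelve stereocentres. The two lactone–cyclopropane triads (C5/C6/C8 and C5′/C6′/C8′) are remote from the ring and from each other, so they cannot be relayed and must be brought in enantiopure by reagent control. On the ring, C12′ and C11′ can be inherited from an epoxide, C10 is α to a latent C9 carbonyl and can be left to thermodynamic control, C11 needs a real stereochemical device, C9 can be set last from a ketone, and the isolated C12 is best taken from the chiral pool. The skipped dienes exclude hydrogenation, radicals, hot base and metal hydrides that move double bonds; the δ-lactones exclude hard nucleophiles; both cyclopropylcarbinyl positions (C9 and the C9′ alkene terminus) exclude free cations. The feature that opens the problem is the pattern around the ring: C11′ bears an alkenyl group (C10′=C9′) and sits next to the oxygen-bearing C12′, the imprint of a vinyl epoxide opened at its allylic C–O bond, while C10 bears the C9 carbinol carbon 1,3 to the ring oxygen through C11, the imprint of an oxa-Michael addition to a C9-keto C10=C11 enone.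

## Retrosynthesis

**Target 33 back to ketone 31 (through 32).** The O–Si bond at C12 and the C9–H bond are cut: the C9 carbinol becomes a ketone and the C12 hydroxyl a silyl ether. Carrying the C9 alcohol through would be worse, because the C9 carbonyl makes C10=C11 an acceptor, makes C10 epimerisable and lets C9 be set last by a reagent. Ketone 31 has one stereocentre fewer and one (C10) under thermodynamic control. The forward steps must reduce a hindered cyclopropyl ketone to the 9R alcohol 32 beside two lactones and five alkenes, then remove silicon without ionising the cyclopropylcarbinol.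

**Ketone 31 back to enone 23 and vinyl epoxide 30 (key disconnection).** Two ring bonds are cut together, C10–C11′ and C11–O. Cutting only C11–O or only C12′–O leaves a branched acyclic chain whose C10/C11′/C12′ triad must still be built. Cutting both divides the C40 skeleton into two C20 halves that already carry their cyclopropyl lactones and skipped dienes. Four ring stereocentres reduce to one trans epoxide plus one E-enone, and neither 23 nor 30 contains the oxolane. The forward reaction must ionise only the allylic C11′–O bond of 30, deliver the C12′ oxygen to C11 and the C10 enolate to C11′ (not C9′) with retention, and select the C11 configuration.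

**Vinyl epoxide 30 back to sulfone 11 and epoxy aldehyde 29; enone 23 back to keto phosphonate 13 and aldehyde 22.** The C9′=C10′ and C10=C11 double bonds are cut. Cutting C8–C9 or C8′–C9′ instead would need a metallated cyclopropane that carries a lactone. Cutting the alkenes lets both halves grow from one cyclopropyl lactone alcohol 9 (via sulfide 10 to 11, via aldehyde 12 to 13). No fragment then has more than three stereocentres. Both olefinations must be E-selective and mild enough for an epoxy aldehyde, an α-silyloxy aldehyde and a δ-lactone.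

**Alcohol 9 back to (E)-butenediol 1.** The lactone C–O and the C4–C5 bond are cut (9 from silyl ether 8, from aldehyde 4 and iodo ester 5 through zinc reagent 6 and hydroxy ester 7), then the two cyclopropane bonds to C7 (4 from cyclopropylmethanol 3, from allylic alcohol 2, from 1). A hydroxyl-directed cyclopropanation of a C5 allylic alcohol was set aside because it is expected to favour the other C5/C6 relationship. Here the ring is set by a chiral boronate and C5 by a chiral titanium catalyst, independently. The precursors are achiral; the forward steps need reagent control twice.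

**Epoxy aldehyde 29 back to dienol 24; aldehyde 22 back to hydroxy lactone 16 and bromide 14.** For 29 the epoxide C–O bonds are cut (29 from epoxy alcohol 28, from trienol 27 by asymmetric epoxidation), then the C2=C3 alkene of ester 26 (from 24 through aldehyde 25). For 22 the amide of 21 is cut back to a Weinreb amide, then the Z-alkene to aldehyde 19 and ylide 20 (from salt 15, from 14); 19 comes from 18, 17 and chiral-pool lactone 16. Both skipped dienes are bought as Z-alkenes or made by one Z-selective Wittig reaction. The forward steps must avoid conjugation of the β,γ-unsaturated aldehyde 25.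

## Roads not taken

**Alternative 1:** the most obvious plan cuts only the C11–O bond. A vanadium-catalysed, hydroxyl-directed epoxidation of the C11=C12 alkene in bishomoallylic alcohol A1 (VO(acac)2, t-BuOOH), with 5-exo-tet opening in the same flask, would give oxolane core A2; the four arms are then attached one by one. The C10/C11′/C12′ triad of A1 must be made first. The directed epoxidation cannot distinguish C11=C12 from the C14′=C15′ alkene (homoallylic to the same hydroxyl), so neither skipped diene can be present. A2 therefore needs four differently protected termini, two late Z-Wittig reactions and two cyclopropane attachments, one through a cyclopropyl nucleophile that cannot carry its lactone. The chosen plan makes the same ring in one step from two finished halves.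

**Alternative 2:** the same two ring bonds are cut, but the acceptor is enal A3. Combined zerovalent palladium and secondary-amine (iminium–enamine) catalysis with 30 would give oxolane-3-carbaldehyde A4, and the amine would control C11. The C8–C9 bond must then be made on A4 by adding a metallated cyclopropane, which cannot bear a δ-lactone, or the whole cyclopropyl lactone must be built after the union with three more stereocentres. The γ-silyloxy group of A3 is also prone to elimination through the dienamine. The enone 23 keeps the cyclopropyl lactone in place before the key step.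

**Alternative 3:** a biomimetic cationic (3+2) union. Lewis-acid ionisation of epoxide 30 would give an allyl cation, to be captured by the C10=C11 alkene of bis-silyl ether A5 with ring closure by the C12′ oxygen. That alkene is unpolarised and flanked by two C–O bonds, so it is a poor nucleophile with no bias between C10 and C11. The cation is conjugated to a cyclopropane and can open; C11′ loses its configuration in a free cation; the skipped dienes compete as nucleophiles. The chosen plan polarises both partners (enolate/enone, allyl–palladium/alkoxide) and keeps C11′ stereospecific.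

Key step: step 22

Assumption: compounds 1, 5, 14, 16 and 24 and the reagents on the Conditions lines are taken as purchasable.

## Steps

Step 1
Reactants: 1 (2E)-but-2-ene-1,4-diol
Product: 2 (2E)-4-{[tert-butyl(diphenyl)silyl]oxy}but-2-en-1-ol
Conditions: NaH (1.0 equiv), THF, 0 °C; then t-BuPh2SiCl (1.0 equiv), 0 → 25 °C
Reagents that add atoms: tert-butyl(chloro)diphenylsilane, CC(C)(C)[Si](Cl)(c1ccccc1)c1ccccc1
Why: Monosilylation of a symmetric diol through its sparingly soluble monosodium alkoxide; no stereocentre is formed and the E-alkene is untouched.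

Step 2
Reactants: 2 (2E)-4-{[tert-butyl(diphenyl)silyl]oxy}but-2-en-1-ol
Product: 3 [(1S,2S)-2-({[tert-butyl(diphenyl)silyl]oxy}methyl)cyclopropyl]methanol
Conditions: Et2Zn, CH2I2, DME, CH2Cl2, −10 °C; then (4R,5R)-2-butyl-N,N,N′,N′-tetramethyl-1,3,2-dioxaborolane-4,5-dicarboxamide (1.2 equiv) and 2, −10 → 25 °C; aq. NH4Cl
Reagents that add atoms: diiodomethane, ICI
Why: Asymmetric Simmons–Smith cyclopropanation (Charette dioxaborolane variant): the zinc alkoxide binds the chiral boronate, which delivers CH2 to one alkene face. With the (4R,5R)-ligand E-allylic alcohols should give the (1S,2S)-cyclopropylmethanol, and the trans ring follows from the E-alkene.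

Step 3
Reactants: 3 [(1S,2S)-2-({[tert-butyl(diphenyl)silyl]oxy}methyl)cyclopropyl]methanol
Product: 4 (1S,2S)-2-({[tert-butyl(diphenyl)silyl]oxy}methyl)cyclopropane-1-carbaldehyde
Conditions: Dess–Martin periodinane, NaHCO3, CH2Cl2, 0 → 25 °C
Reagents that add atoms: none
Why: Dess–Martin oxidation of a primary alcohol; the trans-cyclopropanecarbaldehyde is configurationally stable.

Step 4
Reactants: 4 (1S,2S)-2-({[tert-butyl(diphenyl)silyl]oxy}methyl)cyclopropane-1-carbaldehyde, 5 ethyl 4-iodobutanoate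
Product: 8 (6R)-6-[(1S,2S)-2-({[tert-butyl(diphenyl)silyl]oxy}methyl)cyclopropyl]oxan-2-one, via bis(4-ethoxy-4-oxobutyl)zinc 6 (not isolated), via hydroxy ester 7 (not isolated)
Conditions: 5, Et2Zn, CuI (0.3 mol%), neat, 50 °C, then volatiles off; Ti(OiPr)4 (2 equiv), (1S,2S)-N,N′-cyclohexane-1,2-diylbis(trifluoromethanesulfonamide) (8 mol%), PhMe, −20 °C, then 4; aq. HCl; TsOH·H2O (cat.), PhMe, 40 °C
Reagents that add atoms: none
Why: Iodine–zinc exchange gives the ester-bearing dialkylzinc 6, which adds to 4 under Ti(OiPr)4/chiral bis(sulfonamide) catalysis (catalytic asymmetric alkylzinc addition). The (1S,2S)-ligand should send the alkyl group to the Re face of the aldehyde and set C5 as R by reagent control; acid then closes hydroxy ester 7 to the δ-lactone.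

Step 5
Reactants: 8 (6R)-6-[(1S,2S)-2-({[tert-butyl(diphenyl)silyl]oxy}methyl)cyclopropyl]oxan-2-one
Product: 9 (6R)-6-[(1S,2S)-2-(hydroxymethyl)cyclopropyl]oxan-2-one
Conditions: Bu4NF, AcOH, THF, 0 → 25 °C
Reagents that add atoms: none
Why: Fluoride desilylation; the acetic acid buffer keeps the δ-lactone closed.

Step 6
Reactants: 9 (6R)-6-[(1S,2S)-2-(hydroxymethyl)cyclopropyl]oxan-2-one
Product: 10 (6R)-6-[(1S,2S)-2-{[(1-phenyl-1H-tetrazol-5-yl)sulfanyl]methyl}cyclopropyl]oxan-2-one
Conditions: 1-phenyl-1H-tetrazole-5-thiol, PPh3, diisopropyl azodicarboxylate, THF, 0 → 25 °C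
Reagents that add atoms: 1-phenyl-1H-tetrazole-5-thiol, Sc1nnnn1-c1ccccc1
Why: Mitsunobu thioetherification by SN2 displacement at the primary cyclopropylmethyl carbon; no stereocentre is touched.

Step 7
Reactants: 10 (6R)-6-[(1S,2S)-2-{[(1-phenyl-1H-tetrazol-5-yl)sulfanyl]methyl}cyclopropyl]oxan-2-one
Product: 11 (6R)-6-[(1S,2S)-2-{[(1-phenyl-1H-tetrazol-5-yl)sulfonyl]methyl}cyclopropyl]oxan-2-one
Conditions: mCPBA (2.5 equiv), NaHCO3, CH2Cl2, 0 → 25 °C
Reagents that add atoms: 3-chloroperoxybenzoic acid, OOC(=O)c1cccc(Cl)c1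
Why: Peracid oxidation of sulfide to sulfone; no alkene is present at this stage and the lactone is inert.

Step 8
Reactants: 9 (6R)-6-[(1S,2S)-2-(hydroxymethyl)cyclopropyl]oxan-2-one
Product: 12 (1S,2S)-2-[(2R)-6-oxooxan-2-yl]cyclopropane-1-carbaldehyde
Conditions: Dess–Martin periodinane, NaHCO3, CH2Cl2, 0 → 25 °C
Reagents that add atoms: none
Why: Dess–Martin oxidation; neutral conditions leave the lactone and the trans cyclopropane unchanged.

Step 9
Reactants: 12 (1S,2S)-2-[(2R)-6-oxooxan-2-yl]cyclopropane-1-carbaldehyde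
Product: 13 dimethyl {2-oxo-2-[(1S,2S)-2-[(2R)-6-oxooxan-2-yl]cyclopropyl]ethyl}phosphonate
Conditions: dimethyl (diazomethyl)phosphonate, SnCl2 (0.2 equiv), CH2Cl2, 25 °C
Reagents that add atoms: dimethyl (diazomethyl)phosphonate, COP(=O)(OC)C=[N+]=[N-]
Why: Roskamp-type homologation: Lewis-acid-promoted addition of the diazo compound to the aldehyde, 1,2-hydride shift and loss of N2 give the β-keto phosphonate. No base or hard nucleophile meets the lactone.

Step 10
Reactants: 14 (3Z)-1-bromohex-3-ene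
Product: 15 [(3Z)-hex-3-en-1-yl](triphenyl)phosphonium bromide
Conditions: PPh3, MeCN, reflux
Reagents that add atoms: triphenylphosphine, c1ccc(cc1)P(c1ccccc1)c1ccccc1
Why: SN2 quaternisation of a primary bromide; the Z-alkene is not involved.

Step 11
Reactants: 16 (3S)-3-hydroxyoxolan-2-one
Product: 17 (3S)-3-{[tert-butyl(dimethyl)silyl]oxy}oxolan-2-one
Conditions: t-BuMe2SiCl, imidazole, DMF, 25 °C
Reagents that add atoms: tert-butyl(chloro)dimethylsilane, CC(C)(C)[Si](C)(C)Cl
Why: Silylation of the secondary alcohol; the chiral-pool stereocentre (the future C12) is retained.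

Step 12
Reactants: 17 (3S)-3-{[tert-butyl(dimethyl)silyl]oxy}oxolan-2-one
Product: 18 (2S)-2-{[tert-butyl(dimethyl)silyl]oxy}-4-hydroxy-N-methoxy-N-methylbutanamide
Conditions: MeNH(OMe)·HCl, AlMe3, CH2Cl2, 0 → 25 °C; aq. potassium sodium tartrate
Reagents that add atoms: N,O-dimethylhydroxylamine hydrochloride, CNOC.Cl
Why: Weinreb aminolysis of the lactone by the aluminium amide; the α-silyloxy centre is not enolised under these Lewis-acidic conditions.

Step 13
Reactants: 18 (2S)-2-{[tert-butyl(dimethyl)silyl]oxy}-4-hydroxy-N-methoxy-N-methylbutanamide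
Product: 19 (2S)-2-{[tert-butyl(dimethyl)silyl]oxy}-N-methoxy-N-methyl-4-oxobutanamide
Conditions: Dess–Martin periodinane, NaHCO3, CH2Cl2, 0 °C
Reagents that add atoms: none
Why: Dess–Martin oxidation under buffered conditions; the β-silyloxy aldehyde is used at once to avoid elimination.

Step 14
Reactants: 19 (2S)-2-{[tert-butyl(dimethyl)silyl]oxy}-N-methoxy-N-methyl-4-oxobutanamide, 15 [(3Z)-hex-3-en-1-yl](triphenyl)phosphonium bromide
Product: 21 (2S,4Z,7Z)-2-{[tert-butyl(dimethyl)silyl]oxy}-N-methoxy-N-methyldeca-4,7-dienamide, via hexenylidene phosphorane 20 (not isolated)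
Conditions: 15, NaN(SiMe3)2, THF, −78 → 0 °C; then 19, −78 → 0 °C
Reagents that add atoms: none
Why: Wittig reaction of the salt-free, non-stabilised ylide 20 at low temperature should give the Z-alkene under kinetic control; the Weinreb amide does not react with the ylide at −78 °C.

Step 15
Reactants: 21 (2S,4Z,7Z)-2-{[tert-butyl(dimethyl)silyl]oxy}-N-methoxy-N-methyldeca-4,7-dienamide
Product: 22 (2S,4Z,7Z)-2-{[tert-butyl(dimethyl)silyl]oxy}deca-4,7-dienal
Conditions: iBu2AlH, THF, −78 °C; aq. potassium sodium tartrate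
Reagents that add atoms: none
Why: Hydride reduction of a Weinreb amide stops at the aldehyde through the chelated tetrahedral intermediate; the α-silyloxy aldehyde is used directly.

Step 16
Reactants: 13 dimethyl {2-oxo-2-[(1S,2S)-2-[(2R)-6-oxooxan-2-yl]cyclopropyl]ethyl}phosphonate, 22 (2S,4Z,7Z)-2-{[tert-butyl(dimethyl)silyl]oxy}deca-4,7-dienal
Product: 23 (6R)-6-[(1S,2S)-2-[(2E,4S,6Z,9Z)-4-{[tert-butyl(dimethyl)silyl]oxy}dodeca-2,6,9-trienoyl]cyclopropyl]oxan-2-one
Conditions: LiCl, iPr2NEt, MeCN, 0 → 25 °C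
Reagents that add atoms: none
Why: Horner–Wadsworth–Emmons olefination under amine/LiCl (Masamune–Roush) conditions should give the E-enone; the weak base avoids epimerisation of the α-silyloxy aldehyde and opening of the lactone.

Step 17
Reactants: 24 (3Z,6Z)-nona-3,6-dien-1-ol
Product: 26 ethyl (2E,5Z,8Z)-undeca-2,5,8-trienoate, via (3Z,6Z)-nona-3,6-dienal 25 (not isolated)
Conditions: Dess–Martin periodinane, NaHCO3, CH2Cl2, 0 °C; then Ph3P=CHCO2Et, 0 → 25 °C
Reagents that add atoms: ethyl (triphenyl-λ5-phosphanylidene)acetate, CCOC(=O)C=P(c1ccccc1)(c1ccccc1)c1ccccc1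
Why: Oxidation and Wittig reaction in one flask trap the β,γ-unsaturated aldehyde 25 before it can conjugate; the stabilised ylide gives the E-enoate and leaves both Z-alkenes in place.

Step 18
Reactants: 26 ethyl (2E,5Z,8Z)-undeca-2,5,8-trienoate
Product: 27 (2E,5Z,8Z)-undeca-2,5,8-trien-1-ol
Conditions: iBu2AlH (2.2 equiv), CH2Cl2, −78 °C
Reagents that add atoms: none
Why: 1,2-Reduction of the enoate to the allylic alcohol at low temperature, without isomerisation of the skipped triene.

Step 19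
Reactants: 27 (2E,5Z,8Z)-undeca-2,5,8-trien-1-ol
Product: 28 [(2R,3R)-3-[(2Z,5Z)-octa-2,5-dien-1-yl]oxiran-2-yl]methanol
Conditions: Ti(OiPr)4 (10 mol%), D-(−)-diethyl tartrate (12 mol%), t-BuOOH, 4 Å molecular sieves, CH2Cl2, −20 °C
Reagents that add atoms: tert-butyl hydroperoxide, CC(C)(C)OO
Why: Sharpless asymmetric epoxidation: only the allylic alkene is epoxidised, and with the D-(−)-tartrate an E-allylic alcohol should give the (2R,3R)-epoxy alcohol (the future C11′ and C12′).

Step 20
Reactants: 28 [(2R,3R)-3-[(2Z,5Z)-octa-2,5-dien-1-yl]oxiran-2-yl]methanol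
Product: 29 (2S,3R)-3-[(2Z,5Z)-octa-2,5-dien-1-yl]oxirane-2-carbaldehyde
Conditions: Dess–Martin periodinane, NaHCO3, CH2Cl2, 0 °C
Reagents that add atoms: none
Why: Buffered Dess–Martin oxidation gives the epoxy aldehyde without epimerisation (the descriptor at C-2 changes only through priority); it is used at once.

Step 21
Reactants: 11 (6R)-6-[(1S,2S)-2-{[(1-phenyl-1H-tetrazol-5-yl)sulfonyl]methyl}cyclopropyl]oxan-2-one, 29 (2S,3R)-3-[(2Z,5Z)-octa-2,5-dien-1-yl]oxirane-2-carbaldehyde
Product: 30 (6R)-6-[(1S,2R)-2-{(E)-2-[(2R,3R)-3-[(2Z,5Z)-octa-2,5-dien-1-yl]oxiran-2-yl]ethenyl}cyclopropyl]oxan-2-one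
Conditions: 11, KN(SiMe3)2, DME, −60 °C; then 29, −60 → 25 °C
Reagents that add atoms: none
Why: Julia–Kocienski olefination: addition, Smiles rearrangement and anti elimination should give the E-alkene. The α-sulfonyl cyclopropylmethyl anion does not open, and the low temperature protects epoxide and lactone.

Step 22
Reactants: 23 (6R)-6-[(1S,2S)-2-[(2E,4S,6Z,9Z)-4-{[tert-butyl(dimethyl)silyl]oxy}dodeca-2,6,9-trienoyl]cyclopropyl]oxan-2-one, 30 (6R)-6-[(1S,2R)-2-{(E)-2-[(2R,3R)-3-[(2Z,5Z)-octa-2,5-dien-1-yl]oxiran-2-yl]ethenyl}cyclopropyl]oxan-2-one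
Product: 31 (6R)-6-[(1S,2S)-2-{[(2S,3S,4S,5R)-2-[(1S,3Z,6Z)-1-{[tert-butyl(dimethyl)silyl]oxy}nona-3,6-dien-1-yl]-5-[(2Z,5Z)-octa-2,5-dien-1-yl]-4-{(E)-2-[(1R,2S)-2-[(2R)-6-oxooxan-2-yl]cyclopropyl]ethenyl}oxolan-3-yl]carbonyl}cyclopropyl]oxan-2-one
Conditions: Pd2(dba)3·CHCl3 (5 mol%), Ph2PCH2CH2PPh2 (12 mol%), 4 Å molecular sieves, THF, 0 → 25 °C
Reagents that add atoms: none
Why: Proposed new method: zerovalent palladium ionises the allylic C11′–O bond of 30 with inversion to a syn,syn-η3-allylpalladium alkoxide, whose C12′ oxygen adds reversibly to C11 of enone 23 (oxa-Michael) and whose C10 ketone enolate then attacks the proximal allyl terminus C11′ anti to the metal and releases the catalyst. The closest known reaction type is the palladium-catalysed formal (3+2) cycloaddition of vinyl epoxides with doubly activated Michael acceptors; new here are the mono-activated γ-silyloxy enone and the internal, 1,3-disubstituted allyl unit. The oxolane closes by C–C bond formation in a 5-exo attack on the allyl terminus; the seven-membered alternative through C9′ is disfavoured by ring size and by the cyclopropyl group on C9′. C12′ is carried over from the epoxide untouched and C11′ is set by two inversions (net retention), so the trans epoxide becomes the trans C11′/C12′ pair. C11 is chosen under Curtin–Hammett conditions: the two oxa-Michael adducts interconvert, and only the one that places H-11 in the enolate plane (A(1,3) strain) and the C9 acyl group away from the allyl–palladium unit, that is the all-trans array, should close fast. C10 is α to the ketone, so any C10 epimer should equilibrate under the basic zwitterion to the same all-trans isomer, the most stable of the four. The step needs ionisation of the vinyl epoxide only and no β-hydride loss from the allyl complex: the C12 silyl ether is no leaving group, the lactones meet only a catalytic amount of alkoxide, the chelating diphosphine and low temperature should hold the complex together, and a 1,3-dioxolane from 1,2-addition to the ketone would be an allylic acetal that re-ionises and is no dead end.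

Step 23
Reactants: 31 (6R)-6-[(1S,2S)-2-{[(2S,3S,4S,5R)-2-[(1S,3Z,6Z)-1-{[tert-butyl(dimethyl)silyl]oxy}nona-3,6-dien-1-yl]-5-[(2Z,5Z)-octa-2,5-dien-1-yl]-4-{(E)-2-[(1R,2S)-2-[(2R)-6-oxooxan-2-yl]cyclopropyl]ethenyl}oxolan-3-yl]carbonyl}cyclopropyl]oxan-2-one
Product: 32 (6R)-6-[(1S,2S)-2-[(R)-{(2S,3R,4S,5R)-2-[(1S,3Z,6Z)-1-{[tert-butyl(dimethyl)silyl]oxy}nona-3,6-dien-1-yl]-5-[(2Z,5Z)-octa-2,5-dien-1-yl]-4-{(E)-2-[(1R,2S)-2-[(2R)-6-oxooxan-2-yl]cyclopropyl]ethenyl}oxolan-3-yl}(hydroxy)methyl]cyclopropyl]oxan-2-one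
Conditions: 2-methyl-CBS-oxazaborolidine (0.5 equiv, enantiomer chosen for the 9R configuration), catecholborane (2 equiv), PhMe, −78 → −40 °C; MeOH, aq. NaHCO3
Reagents that add atoms: none
Why: Corey–Bakshi–Shibata reduction: the oxazaborolidine binds the ketone with the oxolanyl group as the large and the cyclopropyl as the small substituent, so the chosen catalyst enantiomer should give the 9R carbinol, the same sense as Felkin–Anh attack anti to C11. Catecholborane at low temperature leaves lactones and alkenes untouched.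

Step 24
Reactants: 32 (6R)-6-[(1S,2S)-2-[(R)-{(2S,3R,4S,5R)-2-[(1S,3Z,6Z)-1-{[tert-butyl(dimethyl)silyl]oxy}nona-3,6-dien-1-yl]-5-[(2Z,5Z)-octa-2,5-dien-1-yl]-4-{(E)-2-[(1R,2S)-2-[(2R)-6-oxooxan-2-yl]cyclopropyl]ethenyl}oxolan-3-yl}(hydroxy)methyl]cyclopropyl]oxan-2-one
Product: 33 (6R)-6-[(1S,2S)-2-[(R)-hydroxy{(2S,3R,4S,5R)-2-[(1S,3Z,6Z)-1-hydroxynona-3,6-dien-1-yl]-5-[(2Z,5Z)-octa-2,5-dien-1-yl]-4-{(E)-2-[(1R,2S)-2-[(2R)-6-oxooxan-2-yl]cyclopropyl]ethenyl}oxolan-3-yl}methyl]cyclopropyl]oxan-2-one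
Conditions: HF·pyridine, pyridine, THF, 0 → 25 °C
Reagents that add atoms: none
Why: Buffered fluoride cleavage of the secondary silyl ether; the conditions should be too mild to ionise the cyclopropylcarbinol, open the lactones or move the skipped dienes.

## Compound list

1 | (2E)-but-2-ene-1,4-diol | OC/C=C/CO | starting material
2 | (2E)-4-{[tert-butyl(diphenyl)silyl]oxy}but-2-en-1-ol | OC/C=C/CO[Si](c1ccccc1)(c1ccccc1)C(C)(C)C | intermediate
3 | [(1S,2S)-2-({[tert-butyl(diphenyl)silyl]oxy}methyl)cyclopropyl]methanol | OC[C@H]1C[C@@H]1CO[Si](c1ccccc1)(c1ccccc1)C(C)(C)C | intermediate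
4 | (1S,2S)-2-({[tert-butyl(diphenyl)silyl]oxy}methyl)cyclopropane-1-carbaldehyde | O=C[C@H]1C[C@@H]1CO[Si](c1ccccc1)(c1ccccc1)C(C)(C)C | intermediate
5 | ethyl 4-iodobutanoate | CCOC(=O)CCCI | starting material
6 | bis(4-ethoxy-4-oxobutyl)zinc | CCOC(=O)CCC[Zn]CCCC(=O)OCC | intermediate
7 | ethyl (5R)-5-[(1S,2S)-2-({[tert-butyl(diphenyl)silyl]oxy}methyl)cyclopropyl]-5-hydroxypentanoate | CC(C)(C)[Si](c1ccccc1)(c1ccccc1)OC[C@H]1C[C@@H]1[C@H](O)CCCC(=O)OCC | intermediate
8 | (6R)-6-[(1S,2S)-2-({[tert-butyl(diphenyl)silyl]oxy}methyl)cyclopropyl]oxan-2-one | CC(C)(C)[Si](c1ccccc1)(c1ccccc1)OC[C@H]1C[C@@H]1[C@H]1CCCC(=O)O1 | intermediate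
9 | (6R)-6-[(1S,2S)-2-(hydroxymethyl)cyclopropyl]oxan-2-one | OC[C@H]1C[C@@H]1[C@H]1CCCC(=O)O1 | intermediate
10 | (6R)-6-[(1S,2S)-2-{[(1-phenyl-1H-tetrazol-5-yl)sulfanyl]methyl}cyclopropyl]oxan-2-one | c1ccccc1-n1nnnc1SC[C@H]1C[C@@H]1[C@H]1CCCC(=O)O1 | intermediate
11 | (6R)-6-[(1S,2S)-2-{[(1-phenyl-1H-tetrazol-5-yl)sulfonyl]methyl}cyclopropyl]oxan-2-one | O=S(=O)(C[C@H]1C[C@@H]1[C@H]1CCCC(=O)O1)c1nnnn1-c1ccccc1 | intermediate
12 | (1S,2S)-2-[(2R)-6-oxooxan-2-yl]cyclopropane-1-carbaldehyde | O=C[C@H]1C[C@@H]1[C@H]1CCCC(=O)O1 | intermediate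
13 | dimethyl {2-oxo-2-[(1S,2S)-2-[(2R)-6-oxooxan-2-yl]cyclopropyl]ethyl}phosphonate | COP(=O)(OC)CC(=O)[C@H]1C[C@@H]1[C@H]1CCCC(=O)O1 | intermediate
14 | (3Z)-1-bromohex-3-ene | BrCC/C=C\CC | starting material
15 | [(3Z)-hex-3-en-1-yl](triphenyl)phosphonium bromide | CC/C=C\CC[P+](c1ccccc1)(c1ccccc1)c1ccccc1.[Br-] | intermediate
16 | (3S)-3-hydroxyoxolan-2-one | O[C@H]1CCOC1=O | starting material
17 | (3S)-3-{[tert-butyl(dimethyl)silyl]oxy}oxolan-2-one | CC(C)(C)[Si](C)(C)O[C@H]1CCOC1=O | intermediate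
18 | (2S)-2-{[tert-butyl(dimethyl)silyl]oxy}-4-hydroxy-N-methoxy-N-methylbutanamide | CON(C)C(=O)[C@H](CCO)O[Si](C)(C)C(C)(C)C | intermediate
19 | (2S)-2-{[tert-butyl(dimethyl)silyl]oxy}-N-methoxy-N-methyl-4-oxobutanamide | CON(C)C(=O)[C@H](CC=O)O[Si](C)(C)C(C)(C)C | intermediate
20 | [(3Z)-hex-3-en-1-ylidene](triphenyl)-λ5-phosphane | CC/C=C\CC=P(c1ccccc1)(c1ccccc1)c1ccccc1 | intermediate
21 | (2S,4Z,7Z)-2-{[tert-butyl(dimethyl)silyl]oxy}-N-methoxy-N-methyldeca-4,7-dienamide | CON(C)C(=O)[C@H](C/C=C\C/C=C\CC)O[Si](C)(C)C(C)(C)C | intermediate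
22 | (2S,4Z,7Z)-2-{[tert-butyl(dimethyl)silyl]oxy}deca-4,7-dienal | O=C[C@H](C/C=C\C/C=C\CC)O[Si](C)(C)C(C)(C)C | intermediate
23 | (6R)-6-[(1S,2S)-2-[(2E,4S,6Z,9Z)-4-{[tert-butyl(dimethyl)silyl]oxy}dodeca-2,6,9-trienoyl]cyclopropyl]oxan-2-one | CC/C=C\C/C=C\C[C@H](O[Si](C)(C)C(C)(C)C)/C=C/C(=O)[C@H]1C[C@@H]1[C@H]1CCCC(=O)O1 | intermediate
24 | (3Z,6Z)-nona-3,6-dien-1-ol | OCC/C=C\C/C=C\CC | starting material
25 | (3Z,6Z)-nona-3,6-dienal | O=CC/C=C\C/C=C\CC | intermediate
26 | ethyl (2E,5Z,8Z)-undeca-2,5,8-trienoate | CCOC(=O)/C=C/C/C=C\C/C=C\CC | intermediate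
27 | (2E,5Z,8Z)-undeca-2,5,8-trien-1-ol | OC/C=C/C/C=C\C/C=C\CC | intermediate
28 | [(2R,3R)-3-[(2Z,5Z)-octa-2,5-dien-1-yl]oxiran-2-yl]methanol | OC[C@H]1O[C@@H]1C/C=C\C/C=C\CC | intermediate
29 | (2S,3R)-3-[(2Z,5Z)-octa-2,5-dien-1-yl]oxirane-2-carbaldehyde | O=C[C@H]1O[C@@H]1C/C=C\C/C=C\CC | intermediate
30 | (6R)-6-[(1S,2R)-2-{(E)-2-[(2R,3R)-3-[(2Z,5Z)-octa-2,5-dien-1-yl]oxiran-2-yl]ethenyl}cyclopropyl]oxan-2-one | CC/C=C\C/C=C\C[C@H]1O[C@@H]1/C=C/[C@H]1C[C@@H]1[C@H]1CCCC(=O)O1 | intermediate
31 | (6R)-6-[(1S,2S)-2-{[(2S,3S,4S,5R)-2-[(1S,3Z,6Z)-1-{[tert-butyl(dimethyl)silyl]oxy}nona-3,6-dien-1-yl]-5-[(2Z,5Z)-octa-2,5-dien-1-yl]-4-{(E)-2-[(1R,2S)-2-[(2R)-6-oxooxan-2-yl]cyclopropyl]ethenyl}oxolan-3-yl]carbonyl}cyclopropyl]oxan-2-one | CC/C=C\C/C=C\C[C@H](O[Si](C)(C)C(C)(C)C)[C@H]1O[C@H](C/C=C\C/C=C\CC)[C@@H](/C=C/[C@H]2C[C@@H]2[C@H]2CCCC(=O)O2)[C@@H]1C(=O)[C@H]1C[C@@H]1[C@H]1CCCC(=O)O1 | intermediate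
32 | (6R)-6-[(1S,2S)-2-[(R)-{(2S,3R,4S,5R)-2-[(1S,3Z,6Z)-1-{[tert-butyl(dimethyl)silyl]oxy}nona-3,6-dien-1-yl]-5-[(2Z,5Z)-octa-2,5-dien-1-yl]-4-{(E)-2-[(1R,2S)-2-[(2R)-6-oxooxan-2-yl]cyclopropyl]ethenyl}oxolan-3-yl}(hydroxy)methyl]cyclopropyl]oxan-2-one | CC/C=C\C/C=C\C[C@H](O[Si](C)(C)C(C)(C)C)[C@H]1O[C@H](C/C=C\C/C=C\CC)[C@@H](/C=C/[C@H]2C[C@@H]2[C@H]2CCCC(=O)O2)[C@@H]1[C@H](O)[C@H]1C[C@@H]1[C@H]1CCCC(=O)O1 | intermediate
33 | (6R)-6-[(1S,2S)-2-[(R)-hydroxy{(2S,3R,4S,5R)-2-[(1S,3Z,6Z)-1-hydroxynona-3,6-dien-1-yl]-5-[(2Z,5Z)-octa-2,5-dien-1-yl]-4-{(E)-2-[(1R,2S)-2-[(2R)-6-oxooxan-2-yl]cyclopropyl]ethenyl}oxolan-3-yl}methyl]cyclopropyl]oxan-2-one | CC/C=C\C/C=C\C[C@H](O)[C@H]1O[C@H](C/C=C\C/C=C\CC)[C@@H](/C=C/[C@H]2C[C@@H]2[C@H]2CCCC(=O)O2)[C@@H]1[C@H](O)[C@H]1C[C@@H]1[C@H]1CCCC(=O)O1 | target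

## Step count and risks

Total step count: 24. Longest linear sequence: 11 steps (1 to 33 through steps 1–7, 21, 22, 23, 24; the branch through steps 1–5, 8, 9, 16, 22, 23, 24 is equally long).

**Step 22 (key step, proposed new method).** Most likely failures are:
- slow oxa-Michael addition to a mono-activated enone, so that the allylpalladium alkoxide decays by β-hydride elimination or isomerisation of the epoxide;
- inner-sphere C–C bond formation, which would erode retention at C11′;
- too little discrimination at C11 in the ring-closing transition states.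

The fallback uses an acceptor of the established, doubly activated class with a traceless second carbonyl group. It sets out from 12, 22 and 30 and returns at 31. Aldehyde 12 is homologated with allyl diazoacetate and SnCl2 (Roskamp reaction) to the allyl β-keto ester F1. Knoevenagel condensation of F1 with aldehyde 22 (piperidinium acetate) gives the alkylidene β-keto ester F2, whose alkene geometry is lost in the enolate. Palladium-catalysed (3+2) cycloaddition of F2 with 30 (Pd2(dba)3·CHCl3, Ph2PCH2CH2PPh2) gives the oxolane-3-carboxylate F3. Pd(PPh3)4 and morpholine then remove the allyl ester with decarboxylation; C10 settles trans to both neighbours on protonation, giving ketone 31.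

**Step 23.** The risk is poor facial selectivity: a chelated rotamer (ketone oxygen with the ring oxygen) delivers hydride to the other face, and slow catalysed reduction of the hindered ketone lets uncatalysed reduction compete. The fallback accepts the other face and inverts; it sets out from 31 and returns at 32. Chelation-controlled reduction with Zn(BH4)2 should give the 9S alcohol F4. Mitsunobu inversion with chloroacetic acid (PPh3, diisopropyl azodicarboxylate) gives the 9R chloroacetate F5, and thiourea with NaHCO3 cleaves the chloroacetate beside the lactones to give 32.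

**Step 21.** The risks are loss of E-selectivity with an α-oxygenated aldehyde, base-induced opening or epimerisation of the epoxy aldehyde, and enolisation of the lactone by the sulfonyl anion. The fallback makes the alkene first and the epoxide last under non-basic coupling conditions; it sets out from 21 and 12 and returns at 30.
- Amide 21 is desilylated (Bu4NF, AcOH) to the hydroxy amide F6, mesylated (MsCl, Et3N) to the mesylate F7, and reduced (iBu2AlH, −78 °C) to the α-mesyloxy aldehyde F8.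
- Aldehyde 12 is converted by Takai olefination (CrCl2, CHI3) to the E-vinyl iodide F9.
- Nozaki–Hiyama–Kishi coupling of F9 with F8 (CrCl2, NiCl2 cat.) should give the anti hydroxy mesylate F10.
- K2CO3 closes the epoxide with inversion at C12′ (S-mesylate to R-epoxide), giving the trans epoxide 30.

**Step 4.** The risks are sluggish transfer of the ester-bearing alkyl group and incomplete catalyst control with the α-chiral cyclopropyl aldehyde, giving C5 epimers. The fallback builds the lactone by allylation and ring-closing metathesis; it sets out from 4 and returns at 8. Brown allylation of 4 with (+)-B-allyldiisopinocampheylborane (from (−)-α-pinene; Re-face attack) gives the homoallylic alcohol F11. Acryloyl chloride with Et3N gives the acrylate F12. Ring-closing metathesis with the second-generation Grubbs catalyst, (H2IMes)(PCy3)Cl2Ru=CHPh, gives the unsaturated lactone F13, and conjugate reduction with [(Ph3P)CuH]6 gives 8.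

Further compounds

F1 | step 22 | prop-2-en-1-yl 3-oxo-3-[(1S,2S)-2-[(2R)-6-oxooxan-2-yl]cyclopropyl]propanoate | C=CCOC(=O)CC(=O)[C@H]1C[C@@H]1[C@H]1CCCC(=O)O1
F2 | step 22 | prop-2-en-1-yl (4S,6Z,9Z)-4-{[tert-butyl(dimethyl)silyl]oxy}-2-{(1S,2S)-2-[(2R)-6-oxooxan-2-yl]cyclopropane-1-carbonyl}dodeca-2,6,9-trienoate (2E/2Z mixture) | CC/C=C\C/C=C\C[C@H](O[Si](C)(C)C(C)(C)C)C=C(C(=O)OCC=C)C(=O)[C@H]1C[C@@H]1[C@H]1CCCC(=O)O1
F3 | step 22 | prop-2-en-1-yl (2S,4S,5R)-2-[(1S,3Z,6Z)-1-{[tert-butyl(dimethyl)silyl]oxy}nona-3,6-dien-1-yl]-5-[(2Z,5Z)-octa-2,5-dien-1-yl]-3-{(1S,2S)-2-[(2R)-6-oxooxan-2-yl]cyclopropane-1-carbonyl}-4-{(E)-2-[(1R,2S)-2-[(2R)-6-oxooxan-2-yl]cyclopropyl]ethenyl}oxolane-3-carboxylate (configuration at C-3 not defined) | CC/C=C\C/C=C\C[C@H](O[Si](C)(C)C(C)(C)C)[C@H]1O[C@H](C/C=C\C/C=C\CC)[C@@H](/C=C/[C@H]2C[C@@H]2[C@H]2CCCC(=O)O2)C1(C(=O)OCC=C)C(=O)[C@H]1C[C@@H]1[C@H]1CCCC(=O)O1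
F4 | step 23 | 9S epimer of 32 (S configuration at the cyclopropyl carbinol carbon) | CC/C=C\C/C=C\C[C@H](O[Si](C)(C)C(C)(C)C)[C@H]1O[C@H](C/C=C\C/C=C\CC)[C@@H](/C=C/[C@H]2C[C@@H]2[C@H]2CCCC(=O)O2)[C@@H]1[C@@H](O)[C@H]1C[C@@H]1[C@H]1CCCC(=O)O1
F5 | step 23 | chloroacetate of 32 (R configuration at the cyclopropyl carbinol carbon) | CC/C=C\C/C=C\C[C@H](O[Si](C)(C)C(C)(C)C)[C@H]1O[C@H](C/C=C\C/C=C\CC)[C@@H](/C=C/[C@H]2C[C@@H]2[C@H]2CCCC(=O)O2)[C@@H]1[C@H](OC(=O)CCl)[C@H]1C[C@@H]1[C@H]1CCCC(=O)O1
F6 | step 21 | (2S,4Z,7Z)-2-hydroxy-N-methoxy-N-methyldeca-4,7-dienamide | CON(C)C(=O)[C@H](C/C=C\C/C=C\CC)O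
F7 | step 21 | (2S,4Z,7Z)-1-[methoxy(methyl)amino]-1-oxodeca-4,7-dien-2-yl methanesulfonate | CON(C)C(=O)[C@H](C/C=C\C/C=C\CC)OS(C)(=O)=O
F8 | step 21 | (2S,4Z,7Z)-1-oxodeca-4,7-dien-2-yl methanesulfonate | O=C[C@H](C/C=C\C/C=C\CC)OS(C)(=O)=O
F9 | step 21 | (6R)-6-[(1S,2S)-2-[(E)-2-iodoethenyl]cyclopropyl]oxan-2-one | I/C=C/[C@H]1C[C@@H]1[C@H]1CCCC(=O)O1
F10 | step 21 | (1E,3R,4S,6Z,9Z)-3-hydroxy-1-[(1R,2S)-2-[(2R)-6-oxooxan-2-yl]cyclopropyl]dodeca-1,6,9-trien-4-yl methanesulfonate | CC/C=C\C/C=C\C[C@H](OS(C)(=O)=O)[C@H](O)/C=C/[C@H]1C[C@@H]1[C@H]1CCCC(=O)O1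
F11 | step 4 | (1R)-1-[(1S,2S)-2-({[tert-butyl(diphenyl)silyl]oxy}methyl)cyclopropyl]but-3-en-1-ol | CC(C)(C)[Si](c1ccccc1)(c1ccccc1)OC[C@H]1C[C@@H]1[C@H](O)CC=C
F12 | step 4 | (1R)-1-[(1S,2S)-2-({[tert-butyl(diphenyl)silyl]oxy}methyl)cyclopropyl]but-3-en-1-yl prop-2-enoate | CC(C)(C)[Si](c1ccccc1)(c1ccccc1)OC[C@H]1C[C@@H]1[C@H](OC(=O)C=C)CC=C
F13 | step 4 | (6R)-6-[(1S,2S)-2-({[tert-butyl(diphenyl)silyl]oxy}methyl)cyclopropyl]-5,6-dihydro-2H-pyran-2-one | CC(C)(C)[Si](c1ccccc1)(c1ccccc1)OC[C@H]1C[C@@H]1[C@H]1CC=CC(=O)O1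
A1 | alternative 1 | (Z)-bishomoallylic alcohol with benzyl, 4-methoxybenzyl and tert-butyldiphenylsilyl ethers and a vinyl branch (stereochemistry as in the SMILES) | O[C@H](CCO[Si](c1ccccc1)(c1ccccc1)C(C)(C)C)[C@@H](C=C)[C@H](COCc1ccc(OC)cc1)/C=C\CCOCc1ccccc1
A2 | alternative 1 | all-trans oxolane core with 2-[3-(benzyloxy)-1-hydroxypropyl], 3-[(4-methoxybenzyloxy)methyl], 4-vinyl and 5-[2-(tert-butyldiphenylsilyloxy)ethyl] arms | c1ccccc1COCC[C@H](O)[C@H]1O[C@H](CCO[Si](c2ccccc2)(c2ccccc2)C(C)(C)C)[C@@H](C=C)[C@@H]1COCc1ccc(OC)cc1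
A3 | alternative 2 | (2E,4S,6Z,9Z)-4-{[tert-butyl(dimethyl)silyl]oxy}dodeca-2,6,9-trienal | CC/C=C\C/C=C\C[C@H](O[Si](C)(C)C(C)(C)C)/C=C/C=O
A4 | alternative 2 | (2S,3S,4S,5R)-2-[(1S,3Z,6Z)-1-{[tert-butyl(dimethyl)silyl]oxy}nona-3,6-dien-1-yl]-5-[(2Z,5Z)-octa-2,5-dien-1-yl]-4-{(E)-2-[(1R,2S)-2-[(2R)-6-oxooxan-2-yl]cyclopropyl]ethenyl}oxolane-3-carbaldehyde | CC/C=C\C/C=C\C[C@H](O[Si](C)(C)C(C)(C)C)[C@H]1O[C@H](C/C=C\C/C=C\CC)[C@@H](/C=C/[C@H]2C[C@@H]2[C@H]2CCCC(=O)O2)[C@@H]1C=O
A5 | alternative 3 | (6R)-6-[(1S,2S)-2-[(1S,2E,4S,6Z,9Z)-1,4-bis{[tert-butyl(dimethyl)silyl]oxy}dodeca-2,6,9-trien-1-yl]cyclopropyl]oxan-2-one | CC/C=C\C/C=C\C[C@H](O[Si](C)(C)C(C)(C)C)/C=C/[C@H](O[Si](C)(C)C(C)(C)C)[C@H]1C[C@@H]1[C@H]1CCCC(=O)O1
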